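**Retrosynthetic overview**
- The acrylic acid is made last, by Knoevenagel–Doebner condensation of the aryl aldehyde, which tolerates the acetate.
- The Ar–C1′ bond and the (E)-C2′=C3′ alkene are not made by cross-coupling. The complete (4′R)-acetoxy chain is hung on the phenol oxygen as a tertiary allyl ether and moved to carbon by a dearomatising [3,3] shift (aromatic Claisen), which also differentiates the two equivalent ortho positions.
- The tertiary C3′–OAr bond comes from Pd-π-allyl etherification of 4-hydroxybenzaldehyde with a γ-hydroxy allylic acetate.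
- The C4′ stereocentre comes from Brown allylboration of (E)-4-acetoxy-2-methylbut-2-enal; the prenyl terminus comes from cross-metathesis.
- No ring is built. The benzene ring is bought as 4-hydroxybenzaldehyde and is only transiently dearomatised in the key step.

Assumption: compound 1 (the industrial C5 vitamin-A aldehyde), (+)-Ipc2B(allyl) solution and 4-hydroxybenzaldehyde are bought; side-chain atoms carry primes, C1′ being the benzylic carbon.

**Step 1**
Reactants: 1 (2E)-4-acetoxy-2-methylbut-2-enal
Product: 3 (2E,4R)-4-hydroxy-3-methylhepta-2,6-dien-1-yl acetate, via borinate ester 2 (not isolated)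
Conditions: (+)-Ipc2B(allyl) (1.3 equiv, 1 M in pentane), Et2O, −78 °C, 3 h; then 3 M aq NaOAc, 30% H2O2, 0 °C → rt
Reagents that add atoms: (+)-B-allyldiisopinocampheylborane, C=CCB([C@H]1C[C@H]2C[C@@H]([C@@H]1C)C2(C)C)[C@H]1C[C@H]2C[C@@H]([C@@H]1C)C2(C)C
Why: Brown allylboration, in which the allyl group is delivered 1,2 through a closed Zimmerman–Traxler chair whose facial bias is fixed by the isopinocampheyl groups; the (+)-reagent (from (−)-α-pinene) is the enantiomer that gives the R carbinol of α-methyl enals (the (−)-reagent gives the S series), about 92–96% ee is expected, and the buffered oxidative work-up spares the primary acetate.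

**Step 2**
Reactants: 3 (2E,4R)-4-hydroxy-3-methylhepta-2,6-dien-1-yl acetate
Product: 4 (2E,4R)-4-hydroxy-3,7-dimethylocta-2,6-dien-1-yl acetate
Conditions: Hoveyda–Grubbs II (3 mol %), 2-methylbut-2-ene (30 equiv), CH2Cl2, 40 °C (sealed), 12 h
Reagents that add atoms: 2-methylbut-2-ene, CC=C(C)C
Why: Olefin cross-metathesis, in which only the monosubstituted terminal alkene engages and is capped as the prenyl group while the trisubstituted allylic-acetate alkene is inert and the C4′ centre is not involved.

**Step 3**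
Reactants: 4 (2E,4R)-4-hydroxy-3,7-dimethylocta-2,6-dien-1-yl acetate; 5 4-hydroxybenzaldehyde
Product: 7 (3RS,4R)-3-(4-formylphenoxy)-3,7-dimethylocta-1,6-dien-4-yl acetate, via hydroxy ether 6 (not isolated)
Conditions: Pd2(dba)3·CHCl3 (2.5 mol %), (±)-DACH-phenyl Trost ligand (7.5 mol %), Et3N (1.5 equiv), CH2Cl2, 0 °C, 4 h; then Ac2O (3 equiv), DMAP (0.1 equiv), same flask, 0 °C → rt
Reagents that add atoms: acetic anhydride, CC(=O)OC(C)=O
Why: Tsuji–Trost O-allylation, in which ionisation of the primary allylic acetate gives a hydroxy-substituted π-allyl-palladium and the phenoxide is delivered under kinetic control, guided by hydrogen bonding to the neighbouring OH as in vinyl-epoxide openings, to the more substituted terminus; DMAP-catalysed acetylation then caps the C4′ hydroxyl, C4′ (R) is untouched, and the new C3′ centre (mixture) is erased in step 4.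

**Step 4**
Reactants: 7 (3RS,4R)-3-(4-formylphenoxy)-3,7-dimethylocta-1,6-dien-4-yl acetate
Product: 9 (2E,4R)-1-(5-formyl-2-hydroxyphenyl)-3,7-dimethylocta-2,6-dien-4-yl acetate, via ortho-dienone 8 (not isolated)
Conditions: o-xylene, BHT (1 mol %), 135 °C, 3 h
Reagents that add atoms: none
Why: Aromatic Claisen rearrangement, a suprafacial [3,3] shift through a chair transition state that breaks aromaticity at either of the two equivalent ortho carbons to give dienone 8, which tautomerises to the phenol; the branched CH(OAc)CH2R group sits pseudo-equatorial and methyl axial, so the new C2′=C3′ bond is E (estimated about 6:1 or better, minor Z isomer removed on AgNO3–silica), the C3′ centre disappears and C4′ (R) is a spectator.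

**Step 5**
Reactants: 9 (2E,4R)-1-(5-formyl-2-hydroxyphenyl)-3,7-dimethylocta-2,6-dien-4-yl acetate
Product: 10 (2E,4R)-1-(5-formyl-2-methoxyphenyl)-3,7-dimethylocta-2,6-dien-4-yl acetate
Conditions: MeI (3 equiv), K2CO3 (2 equiv), acetone, 40 °C, 4 h
Reagents that add atoms: iodomethane, CI
Why: Williamson ether synthesis on the acidic para-formyl phenol under anhydrous carbonate conditions that leave the secondary acetate and the aldehyde alone.

**Step 6**
Reactants: 10 (2E,4R)-1-(5-formyl-2-methoxyphenyl)-3,7-dimethylocta-2,6-dien-4-yl acetate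
Product: 12 (2E)-3-{3-[(2E,4R)-4-acetoxy-3,7-dimethylocta-2,6-dien-1-yl]-4-methoxyphenyl}prop-2-enoic acid, via arylidenemalonic acid 11 (not isolated)
Conditions: malonic acid (2.5 equiv), pyridine, piperidine (0.1 equiv), 85 °C, 3 h; then cold 1 M HCl
Reagents that add atoms: malonic acid, OC(=O)CC(=O)O
Why: Knoevenagel–Doebner condensation, in which the arylidenemalonic acid loses CO2 in pyridine to give the thermodynamically favoured (E)-cinnamic acid directly as the free acid, so no ester hydrolysis is needed that would endanger the acetate.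

**Compound list**
1 | (2E)-4-acetoxy-2-methylbut-2-enal | CC(=O)OC/C=C(\C)C=O | starting material
2 | (2E,4R)-4-[bis(isopinocampheyl)boranyloxy]-3-methylhepta-2,6-dien-1-yl acetate (borinate ester) | CC(=O)OC/C=C(\C)[C@H](OB([C@H]1C[C@H]2C[C@@H]([C@@H]1C)C2(C)C)[C@H]1C[C@H]2C[C@@H]([C@@H]1C)C2(C)C)CC=C | intermediate (not isolated)
3 | (2E,4R)-4-hydroxy-3-methylhepta-2,6-dien-1-yl acetate | CC(=O)OC/C=C(\C)[C@H](O)CC=C | intermediate
4 | (2E,4R)-4-hydroxy-3,7-dimethylocta-2,6-dien-1-yl acetate | CC(=O)OC/C=C(\C)[C@H](O)CC=C(C)C | intermediate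
5 | 4-hydroxybenzaldehyde | O=Cc1ccc(O)cc1 | starting material
6 | 4-{[(3RS,4R)-4-hydroxy-3,7-dimethylocta-1,6-dien-3-yl]oxy}benzaldehyde | C=CC(C)(Oc1ccc(C=O)cc1)[C@H](O)CC=C(C)C | intermediate (not isolated)
7 | (3RS,4R)-3-(4-formylphenoxy)-3,7-dimethylocta-1,6-dien-4-yl acetate | C=CC(C)(Oc1ccc(C=O)cc1)[C@H](OC(C)=O)CC=C(C)C | intermediate
8 | (2E,4R)-1-[(1RS)-3-formyl-6-oxocyclohexa-2,4-dien-1-yl]-3,7-dimethylocta-2,6-dien-4-yl acetate | O=CC1=CC(C/C=C(\C)[C@@H](CC=C(C)C)OC(C)=O)C(=O)C=C1 | intermediate (not isolated)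
9 | (2E,4R)-1-(5-formyl-2-hydroxyphenyl)-3,7-dimethylocta-2,6-dien-4-yl acetate | O=Cc1ccc(O)c(C/C=C(\C)[C@@H](CC=C(C)C)OC(C)=O)c1 | intermediate
10 | (2E,4R)-1-(5-formyl-2-methoxyphenyl)-3,7-dimethylocta-2,6-dien-4-yl acetate | COc1ccc(C=O)cc1C/C=C(\C)[C@@H](CC=C(C)C)OC(C)=O | intermediate
11 | 2-({3-[(2E,4R)-4-acetoxy-3,7-dimethylocta-2,6-dien-1-yl]-4-methoxyphenyl}methylidene)propanedioic acid | COc1ccc(C=C(C(=O)O)C(=O)O)cc1C/C=C(\C)[C@@H](CC=C(C)C)OC(C)=O | intermediate (not isolated)
12 | (2E)-3-{3-[(2E,4R)-4-acetoxy-3,7-dimethylocta-2,6-dien-1-yl]-4-methoxyphenyl}prop-2-enoic acid (CNP0206859.1) | COc1ccc(/C=C/C(=O)O)cc1C/C=C(\C)[C@@H](CC=C(C)C)OC(C)=O | target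

**Step count and risks**
Total step count: 6. Longest linear sequence: 6 steps (1 → 3 → 4 → 7 → 9 → 10 → 12); 4-hydroxybenzaldehyde 5 enters at step 3.

The three steps most likely to fail:

Step 4 (Claisen rearrangement). The E:Z ratio rests only on the size difference between methyl and the acetoxyalkyl group, and the tertiary ether can also eliminate to phenol and diene. The fallback sets out from 4 and gives up the O-to-C transposition. A Pd-catalysed allyl–aryl Suzuki coupling of 4 with commercial (5-formyl-2-methoxyphenyl)boronic acid (Pd2(dba)3, PPh3, KF, THF–H2O, 50 °C) joins the aryl group to the unhindered CH2 terminus and carries over the E geometry of 4. This gives 3-[(2E,4R)-4-hydroxy-3,7-dimethylocta-2,6-dien-1-yl]-4-methoxybenzaldehyde F1. Acetylation (Ac2O, pyridine, DMAP) then gives 10, where the route is rejoined.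

Step 3 (branched etherification). The phenoxide may go to the CH2 terminus to give the linear ether, or the tertiary ether may re-ionise. The fallback sets out from 4 and replaces the ether by direct dearomatising C-alkylation of the phenoxide.
- K2CO3 in MeOH removes the primary acetate to give (2E,4R)-3,7-dimethylocta-2,6-diene-1,4-diol F2.
- CBr4/PPh3 (CH2Cl2, −20 °C) converts only the primary allylic hydroxyl, giving (2E,4R)-1-bromo-3,7-dimethylocta-2,6-dien-4-ol F3.
- Ac2O/pyridine gives (2E,4R)-1-bromo-3,7-dimethylocta-2,6-dien-4-yl acetate F4.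
- The sodium salt of 5 (NaH, toluene, rt → 50 °C) is alkylated at the ortho carbon by F4 within the contact ion pair. This passes through the same dienone 8 and comes back to the route at 9, with the alkene geometry inherited from 1.

Step 6 (Knoevenagel–Doebner). The allylic acetate may not survive hot pyridine/piperidine. The fallback sets out from 10. Horner–Wadsworth–Emmons olefination with 2-(trimethylsilyl)ethyl (diethoxyphosphoryl)acetate (LiCl, DBU, MeCN, rt) gives 2-(trimethylsilyl)ethyl (2E)-3-{3-[(2E,4R)-4-acetoxy-3,7-dimethylocta-2,6-dien-1-yl]-4-methoxyphenyl}prop-2-enoate F5. Fluoride (TASF, DMF, 0 °C) then releases the acid 12 without touching the acetate.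

**Further compounds**
F1 | step 4 | 3-[(2E,4R)-4-hydroxy-3,7-dimethylocta-2,6-dien-1-yl]-4-methoxybenzaldehyde | COc1ccc(C=O)cc1C/C=C(\C)[C@H](O)CC=C(C)C
F2 | step 3 | (2E,4R)-3,7-dimethylocta-2,6-diene-1,4-diol | OC/C=C(\C)[C@H](O)CC=C(C)C
F3 | step 3 | (2E,4R)-1-bromo-3,7-dimethylocta-2,6-dien-4-ol | BrC/C=C(\C)[C@H](O)CC=C(C)C
F4 | step 3 | (2E,4R)-1-bromo-3,7-dimethylocta-2,6-dien-4-yl acetate | BrC/C=C(\C)[C@H](OC(C)=O)CC=C(C)C
F5 | step 6 | 2-(trimethylsilyl)ethyl (2E)-3-{3-[(2E,4R)-4-acetoxy-3,7-dimethylocta-2,6-dien-1-yl]-4-methoxyphenyl}prop-2-enoate | COc1ccc(/C=C/C(=O)OCC[Si](C)(C)C)cc1C/C=C(\C)[C@@H](CC=C(C)C)OC(C)=O
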